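The route rests on disconnecting the C2–C3 bond of the dihydropyranone ring C. C2 is both benzylic to ring B and bonded to the ring oxygen O1, so in an aryl benzyl ether precursor its C–H bonds are activated and lie 1,6 to C3, the carbon alpha to the C4 ketone. With C3 as a diazo carbon, a chiral dirhodium carboxylate converts an achiral 2-(benzyloxy)aryl diazomethyl ketone into the flavanone by intramolecular carbene C–H insertion: one operation closes ring C, forms C2–C3 and sets the 2S centre. The precursor is the protected phloroacetophenone ether of a 3-geranyl-2,4-dioxygenated benzyl alcohol, assembled by directed metalation, Mitsunobu coupling and diazo transfer.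

Key step: step 7

Assumption: the sense of induction of Rh2(BSP)4 (BSP = N-benzenesulfonylprolinate) in step 7 cannot be predicted with certainty for this substrate; the catalyst enantiomer giving 2S is chosen by a trial on the parent 2-benzyloxy diazoketone.

Step 1
Reactants: 1 resorcinol
Product: 2 1,3-bis(methoxymethoxy)benzene
Conditions: NaH (2.4 equiv), MOMCl (2.4 equiv), DMF, 0 °C to rt
Reagents that add atoms: chloromethyl methyl ether (MOMCl), COCCl
Why: Williamson-type O-alkylation of the bis-phenoxide with the reactive chloromethyl ether should give the bis-acetal whose oxygen atoms later direct both metalations.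

Step 2
Reactants: 2 1,3-bis(methoxymethoxy)benzene; 3 geranyl bromide, (2E)-1-bromo-3,7-dimethylocta-2,6-diene
Product: 5 2-[(2E)-3,7-dimethylocta-2,6-dien-1-yl]-1,3-bis(methoxymethoxy)benzene, via 2-lithio-1,3-bis(methoxymethoxy)benzene 4 (not isolated)
Conditions: n-BuLi (1.1 equiv), THF, 0 °C to rt; CuI (10 mol%), −78 °C; 3, −78 °C to rt
Reagents that add atoms: n-butyllithium, [Li]CCCC (supplies only the lithium of intermediate 4)
Why: Directed ortho-metalation between the two cooperating MOM ethers followed by copper-mediated SN2 allylation with the primary allylic bromide should place the geranyl group at C2 with its E geometry intact.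

Step 3
Reactants: 5 2-[(2E)-3,7-dimethylocta-2,6-dien-1-yl]-1,3-bis(methoxymethoxy)benzene
Product: 7 {3-[(2E)-3,7-dimethylocta-2,6-dien-1-yl]-2,4-bis(methoxymethoxy)phenyl}methanol, via aryllithium 6 (not isolated)
Conditions: n-BuLi (1.2 equiv), TMEDA, THF, 0 °C; dry (CH2O)n (excess), −78 °C to rt; aq. NH4Cl
Reagents that add atoms: paraformaldehyde as formaldehyde, C=O; n-butyllithium, [Li]CCCC (supplies only the lithium of intermediate 6)
Why: Directed ortho-metalation by a MOM ether at C4 (C4 and C6 are equivalent) and 1,2-addition of the aryllithium to formaldehyde should give the benzylic alcohol directly.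

Step 4
Reactants: 8 2,4,6-trihydroxyacetophenone (dried)
Product: 9 1-[2-hydroxy-4,6-bis(triisopropylsilyloxy)phenyl]ethan-1-one
Conditions: TIPSCl (2.1 equiv), imidazole (4 equiv), DMF, 0 °C to rt
Reagents that add atoms: triisopropylsilyl chloride, CC(C)[Si](Cl)(C(C)C)C(C)C
Why: Chemoselective silylation should cap the 4-OH and one of the two equivalent ortho OH groups, while the last ortho OH stays free because it is hydrogen-bonded to the carbonyl and the silyl chloride is bulky.

Step 5
Reactants: 7 {3-[(2E)-3,7-dimethylocta-2,6-dien-1-yl]-2,4-bis(methoxymethoxy)phenyl}methanol; 9 1-[2-hydroxy-4,6-bis(triisopropylsilyloxy)phenyl]ethan-1-one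
Product: 10 1-[2-({3-[(2E)-3,7-dimethylocta-2,6-dien-1-yl]-2,4-bis(methoxymethoxy)phenyl}methoxy)-4,6-bis(triisopropylsilyloxy)phenyl]ethan-1-one
Conditions: PPh3, DIAD, THF, 0 °C to rt
Reagents that add atoms: none
Why: Mitsunobu etherification lets the chelated but acidic phenol of 9 displace the oxyphosphonium of the primary benzylic alcohol 7 by SN2 under neutral conditions, which spare the acid-labile electron-rich benzyl ether, the MOM groups and the silyl ethers.

Step 6
Reactants: 10 the aryl methyl ketone of step 5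
Product: 13 2-diazo-1-[2-({3-[(2E)-3,7-dimethylocta-2,6-dien-1-yl]-2,4-bis(methoxymethoxy)phenyl}methoxy)-4,6-bis(triisopropylsilyloxy)phenyl]ethan-1-one, via lithium enolate 11 (not isolated), via trifluoroacetyl diketone 12 (not isolated)
Conditions: LiN(SiMe3)2 (1.1 equiv), THF, −78 °C; CF3CO2CH2CF3 (1.2 equiv), −78 °C; aq. NH4Cl; then MsN3 (1.5 equiv), Et3N (1.5 equiv), H2O (1 equiv), MeCN, rt
Reagents that add atoms: methanesulfonyl azide, CS(=O)(=O)N=[N+]=[N-] (both diazo nitrogens); 2,2,2-trifluoroethyl trifluoroacetate, O=C(OCC(F)(F)F)C(F)(F)F (trifluoroacetyl group of intermediate 12 only); LiN(SiMe3)2, [Li]N([Si](C)(C)C)[Si](C)(C)C (lithium of intermediate 11 only)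
Why: Detrifluoroacetylative diazo transfer of the Regitz type should work because the kinetic enolate of the methyl ketone is C-trifluoroacetylated, the activated 1,3-diketone takes the diazo group from MsN3 and the trifluoroacetyl group leaves on the sulfonamide, all under base that the ethers tolerate.

Step 7
Reactants: 13 the diazoketone of step 6
Product: 14 (2S)-2-{3-[(2E)-3,7-dimethylocta-2,6-dien-1-yl]-2,4-bis(methoxymethoxy)phenyl}-5,7-bis(triisopropylsilyloxy)-2,3-dihydro-4H-chromen-4-one
Conditions: Rh2(BSP)4 (1 mol%, the enantiomer that delivers the (2S)-flavanone), CH2Cl2, rt, 13 added over 6 h by syringe pump at high dilution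
Reagents that add atoms: none
Why: Rh2(BSP)4 expels N2 from 13 and the resulting electrophilic divalent-rhodium carbene at C3 inserts into one C–H bond of the ArO–CH2–Ar′ group through a concerted, asynchronous three-centre transition state with hydride-like character, which forms C2–C3 and releases the catalyst. The closest known reaction is the dirhodium-carboxylate-catalysed intramolecular C–H insertion of 2-alkoxyaryl diazoketones to chroman-4-ones, including its enantioselective variant with N-arylsulfonylprolinate ligands. Ring C closes as a six-membered ring by 1,6-C–H insertion (cyclic array C3–C4–C4a–C8a–O1–C2), an insertion mode to which exo or endo descriptors do not apply. The C2 centre is set under catalyst control: the chiral prolinate ligands decide which of the two enantiotopic benzylic hydrogens is replaced, with retention at carbon, the substrate itself being achiral. The step needs insertion to win over oxonium-ylide formation at O1 with 1,2-benzyl shift, over insertion at other sites and over cyclopropanation of the geranyl alkenes. The substrate secures this because the only C–H bonds 1,6 to the carbene are the doubly activated OCH2 hydrogens (alpha to oxygen, benzylic to the electron-rich ring B), the other ortho oxygen carries a bulky triisopropylsilyl group with no activated C–H in reach, O1 is a poorly nucleophilic vinylogous-ester oxygen, and the alkenes cannot reach the carbene within the molecule while slow addition suppresses intermolecular reactions.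

Step 8
Reactants: 14 the protected flavanone of step 7
Product: 16 Sanggenol A, via tetrasilyl ether 15 (not isolated)
Conditions: TMSOTf (5 equiv), 2,2′-bipyridyl (7 equiv), MeCN/CH2Cl2, 0 °C to rt; then HF·pyridine, pyridine, THF, 0 °C; pH 7 sodium phosphate buffer work-up
Reagents that add atoms: trimethylsilyl triflate, C[Si](C)(C)OS(=O)(=O)C(F)(F)F (trimethylsilyl groups of intermediate 15 only)
Why: Silyl triflate–bipyridyl exchange should turn the two aryl MOM ethers into aryl trimethylsilyl ethers without protic acid, and buffered fluoride then cleaves all four aryl silyl ethers (protecting-group removal by Si–O to Si–F exchange) under conditions meant to leave the C2–O1 bond, the 2S centre and the geranyl alkenes untouched.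

Compound list
1 | resorcinol (benzene-1,3-diol) | Oc1cccc(O)c1 | starting material
2 | 1,3-bis(methoxymethoxy)benzene | COCOc1cccc(OCOC)c1 | intermediate
3 | geranyl bromide, (2E)-1-bromo-3,7-dimethylocta-2,6-diene | CC(C)=CCC/C(C)=C/CBr | starting material
4 | 2-lithio-1,3-bis(methoxymethoxy)benzene | [Li]c1c(OCOC)cccc1OCOC | intermediate (not isolated)
5 | 2-[(2E)-3,7-dimethylocta-2,6-dien-1-yl]-1,3-bis(methoxymethoxy)benzene | CC(C)=CCC/C(C)=C/Cc1c(OCOC)cccc1OCOC | intermediate
6 | {3-[(2E)-3,7-dimethylocta-2,6-dien-1-yl]-2,4-bis(methoxymethoxy)phenyl}lithium | CC(C)=CCC/C(C)=C/Cc1c(OCOC)ccc([Li])c1OCOC | intermediate (not isolated)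
7 | {3-[(2E)-3,7-dimethylocta-2,6-dien-1-yl]-2,4-bis(methoxymethoxy)phenyl}methanol | CC(C)=CCC/C(C)=C/Cc1c(OCOC)ccc(CO)c1OCOC | intermediate
8 | 2,4,6-trihydroxyacetophenone | CC(=O)c1c(O)cc(O)cc1O | starting material
9 | 1-[2-hydroxy-4,6-bis(triisopropylsilyloxy)phenyl]ethan-1-one | CC(=O)c1c(O)cc(O[Si](C(C)C)(C(C)C)C(C)C)cc1O[Si](C(C)C)(C(C)C)C(C)C | intermediate
10 | 1-[2-({3-[(2E)-3,7-dimethylocta-2,6-dien-1-yl]-2,4-bis(methoxymethoxy)phenyl}methoxy)-4,6-bis(triisopropylsilyloxy)phenyl]ethan-1-one | CC(C)=CCC/C(C)=C/Cc1c(OCOC)ccc(COc2cc(O[Si](C(C)C)(C(C)C)C(C)C)cc(O[Si](C(C)C)(C(C)C)C(C)C)c2C(C)=O)c1OCOC | intermediate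
11 | lithium enolate of 10 | CC(C)=CCC/C(C)=C/Cc1c(OCOC)ccc(COc2cc(O[Si](C(C)C)(C(C)C)C(C)C)cc(O[Si](C(C)C)(C(C)C)C(C)C)c2C(=C)O[Li])c1OCOC | intermediate (not isolated)
12 | 4,4,4-trifluoro-1-aryl-butane-1,3-dione from 10 (trifluoroacetyl diketone) | CC(C)=CCC/C(C)=C/Cc1c(OCOC)ccc(COc2cc(O[Si](C(C)C)(C(C)C)C(C)C)cc(O[Si](C(C)C)(C(C)C)C(C)C)c2C(=O)CC(=O)C(F)(F)F)c1OCOC | intermediate (not isolated)
13 | 2-diazo-1-[2-({3-[(2E)-3,7-dimethylocta-2,6-dien-1-yl]-2,4-bis(methoxymethoxy)phenyl}methoxy)-4,6-bis(triisopropylsilyloxy)phenyl]ethan-1-one | CC(C)=CCC/C(C)=C/Cc1c(OCOC)ccc(COc2cc(O[Si](C(C)C)(C(C)C)C(C)C)cc(O[Si](C(C)C)(C(C)C)C(C)C)c2C(=O)C=[N+]=[N-])c1OCOC | intermediate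
14 | (2S)-2-{3-[(2E)-3,7-dimethylocta-2,6-dien-1-yl]-2,4-bis(methoxymethoxy)phenyl}-5,7-bis(triisopropylsilyloxy)-2,3-dihydro-4H-chromen-4-one | CC(C)=CCC/C(C)=C/Cc1c(OCOC)ccc([C@@H]2CC(=O)c3c(O[Si](C(C)C)(C(C)C)C(C)C)cc(O[Si](C(C)C)(C(C)C)C(C)C)cc3O2)c1OCOC | intermediate
15 | (2S)-2-{3-[(2E)-3,7-dimethylocta-2,6-dien-1-yl]-2,4-bis(trimethylsilyloxy)phenyl}-5,7-bis(triisopropylsilyloxy)-2,3-dihydro-4H-chromen-4-one | CC(C)=CCC/C(C)=C/Cc1c(O[Si](C)(C)C)ccc([C@@H]2CC(=O)c3c(O[Si](C(C)C)(C(C)C)C(C)C)cc(O[Si](C(C)C)(C(C)C)C(C)C)cc3O2)c1O[Si](C)(C)C | intermediate (not isolated)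
16 | Sanggenol A, (2S)-2-{3-[(2E)-3,7-dimethylocta-2,6-dien-1-yl]-2,4-dihydroxyphenyl}-5,7-dihydroxy-2,3-dihydro-4H-chromen-4-one | CC(C)=CCC/C(C)=C/Cc1c(O)ccc([C@@H]2CC(=O)c3c(O)cc(O)cc3O2)c1O | target

Total step count: 8 steps.
Longest linear sequence: 7 steps (steps 1, 2, 3, 5, 6, 7, 8); step 4 prepares the ring A partner separately.

Steps most likely to fail

1. Step 7. The carbene may attack the ether oxygen O1 faster than the C–H bond, so that an oxonium ylide forms and the electron-rich benzyl group shifts to carbon (1,2-Stevens shift) to give a benzofuranone. The catalyst may also discriminate poorly between the two enantiotopic benzylic hydrogens. The fallback gives up the carbene and makes the C2–aryl bond on a preformed ring C instead, using known chemistry. It sets out from 6 (generated from 5 as in step 3) and from 9. Aryllithium 6 is trapped with B(OiPr)3 and hydrolysed with aq. NH4Cl to {3-[(2E)-3,7-dimethylocta-2,6-dien-1-yl]-2,4-bis(methoxymethoxy)phenyl}boronic acid F1. Ketone 9 is condensed with Me2NCH(OMe)2 (toluene, 90 °C) to the enaminone F2, which should close with loss of dimethylamine under cat. TsOH in CH2Cl2 to 5,7-bis(triisopropylsilyloxy)chromone F3. Enantioselective 1,4-addition of F1 to F3 (Pd(OCOCF3)2, the t-BuPyOX antipode that gives 2S, NH4PF6, H2O, ClCH2CH2Cl, 60 °C; or a monovalent-rhodium/chiral diene catalyst) should then give 14, where the route is rejoined before step 8.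

2. Step 8. The Lewis-acidic exchange stage may ionise the C2–O1 bond of 14, which is benzylic to a 2,4-dioxygenated ring, and so erode the 2S centre. The hindered 2′-MOM ether may also exchange incompletely. The fallback removes MOM from the ring B building block before any sensitive bond exists, so that the last step is a buffered desilylation only. It sets out from 6 and returns at 16:
- A DMF quench of 6 should give the aldehyde F4.
- 3 M HCl/MeOH at rt should free the acid-stable salicylaldehyde F5.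
- TBSCl, imidazole, DMF should give the bis-silyl ether F6.
- NaBH4, MeOH/THF, −20 °C should give the benzylic alcohol F7.
- Mitsunobu coupling with 9 as in step 5 should give the ketone F8.
- The sequence of step 6, through the lithium enolate F9 and the trifluoroacetyl diketone F10, should give the diazoketone F11.
- Insertion as in step 7 should give the all-silyl flavanone F12.
- One treatment with HF·pyridine/pyridine in THF at 0 °C should then give 16.

3. Step 3. Metalation may occur at the benzylic and allylic CH2 of the geranyl chain in competition with ring lithiation, and the hindered aryllithium may be captured poorly by polymeric formaldehyde. The fallback reverses the order so that the geranyl group enters last. It sets out from 1 and returns at 7, before step 5. Vilsmeier–Haack formylation (POCl3, DMF, MeCN; then H2O) should give 2,4-dihydroxybenzaldehyde F13. NaH/MOMCl should give 2,4-bis(methoxymethoxy)benzaldehyde F14, and NaBH4 in MeOH the benzylic alcohol F15. n-BuLi (2.2 equiv), TMEDA, THF, 0 °C should form the O,C-dilithio species F16, metalated between the two MOM ethers. CuI followed by geranyl bromide 3 should then give 7.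

Further compounds
F1 | step 7 | {3-[(2E)-3,7-dimethylocta-2,6-dien-1-yl]-2,4-bis(methoxymethoxy)phenyl}boronic acid | CC(C)=CCC/C(C)=C/Cc1c(OCOC)ccc(B(O)O)c1OCOC
F2 | step 7 | (2E)-3-(dimethylamino)-1-[2-hydroxy-4,6-bis(triisopropylsilyloxy)phenyl]prop-2-en-1-one | CN(C)/C=C/C(=O)c1c(O)cc(O[Si](C(C)C)(C(C)C)C(C)C)cc1O[Si](C(C)C)(C(C)C)C(C)C
F3 | step 7 | 5,7-bis(triisopropylsilyloxy)-4H-chromen-4-one | O=c1ccoc2cc(O[Si](C(C)C)(C(C)C)C(C)C)cc(O[Si](C(C)C)(C(C)C)C(C)C)c12
F4 | step 8 | 3-[(2E)-3,7-dimethylocta-2,6-dien-1-yl]-2,4-bis(methoxymethoxy)benzaldehyde | CC(C)=CCC/C(C)=C/Cc1c(OCOC)ccc(C=O)c1OCOC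
F5 | step 8 | 3-[(2E)-3,7-dimethylocta-2,6-dien-1-yl]-2,4-dihydroxybenzaldehyde | CC(C)=CCC/C(C)=C/Cc1c(O)ccc(C=O)c1O
F6 | step 8 | 2,4-bis(tert-butyldimethylsilyloxy)-3-[(2E)-3,7-dimethylocta-2,6-dien-1-yl]benzaldehyde | CC(C)=CCC/C(C)=C/Cc1c(O[Si](C)(C)C(C)(C)C)ccc(C=O)c1O[Si](C)(C)C(C)(C)C
F7 | step 8 | {2,4-bis(tert-butyldimethylsilyloxy)-3-[(2E)-3,7-dimethylocta-2,6-dien-1-yl]phenyl}methanol | CC(C)=CCC/C(C)=C/Cc1c(O[Si](C)(C)C(C)(C)C)ccc(CO)c1O[Si](C)(C)C(C)(C)C
F8 | step 8 | 1-[2-({2,4-bis(tert-butyldimethylsilyloxy)-3-[(2E)-3,7-dimethylocta-2,6-dien-1-yl]phenyl}methoxy)-4,6-bis(triisopropylsilyloxy)phenyl]ethan-1-one | CC(C)=CCC/C(C)=C/Cc1c(O[Si](C)(C)C(C)(C)C)ccc(COc2cc(O[Si](C(C)C)(C(C)C)C(C)C)cc(O[Si](C(C)C)(C(C)C)C(C)C)c2C(C)=O)c1O[Si](C)(C)C(C)(C)C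
F9 | step 8 | lithium enolate of F8 | CC(C)=CCC/C(C)=C/Cc1c(O[Si](C)(C)C(C)(C)C)ccc(COc2cc(O[Si](C(C)C)(C(C)C)C(C)C)cc(O[Si](C(C)C)(C(C)C)C(C)C)c2C(=C)O[Li])c1O[Si](C)(C)C(C)(C)C
F10 | step 8 | trifluoroacetyl diketone from F8 | CC(C)=CCC/C(C)=C/Cc1c(O[Si](C)(C)C(C)(C)C)ccc(COc2cc(O[Si](C(C)C)(C(C)C)C(C)C)cc(O[Si](C(C)C)(C(C)C)C(C)C)c2C(=O)CC(=O)C(F)(F)F)c1O[Si](C)(C)C(C)(C)C
F11 | step 8 | 1-[2-({2,4-bis(tert-butyldimethylsilyloxy)-3-[(2E)-3,7-dimethylocta-2,6-dien-1-yl]phenyl}methoxy)-4,6-bis(triisopropylsilyloxy)phenyl]-2-diazoethan-1-one | CC(C)=CCC/C(C)=C/Cc1c(O[Si](C)(C)C(C)(C)C)ccc(COc2cc(O[Si](C(C)C)(C(C)C)C(C)C)cc(O[Si](C(C)C)(C(C)C)C(C)C)c2C(=O)C=[N+]=[N-])c1O[Si](C)(C)C(C)(C)C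
F12 | step 8 | (2S)-2-{2,4-bis(tert-butyldimethylsilyloxy)-3-[(2E)-3,7-dimethylocta-2,6-dien-1-yl]phenyl}-5,7-bis(triisopropylsilyloxy)-2,3-dihydro-4H-chromen-4-one | CC(C)=CCC/C(C)=C/Cc1c(O[Si](C)(C)C(C)(C)C)ccc([C@@H]2CC(=O)c3c(O[Si](C(C)C)(C(C)C)C(C)C)cc(O[Si](C(C)C)(C(C)C)C(C)C)cc3O2)c1O[Si](C)(C)C(C)(C)C
F13 | step 3 | 2,4-dihydroxybenzaldehyde | O=Cc1ccc(O)cc1O
F14 | step 3 | 2,4-bis(methoxymethoxy)benzaldehyde | COCOc1ccc(C=O)c(OCOC)c1
F15 | step 3 | [2,4-bis(methoxymethoxy)phenyl]methanol | COCOc1ccc(CO)c(OCOC)c1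
F16 | step 3 | lithium [3-lithio-2,4-bis(methoxymethoxy)phenyl]methanolate | [Li]OCc1ccc(OCOC)c([Li])c1OCOC
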